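Numbering (germacrane): C1 carbinol, C2 and C3 CH2, C4(C15)–C5 oxirane, C6 lactone CH–O, C7=C11 butenolide alkene, C8 tiglate carbon, C9=C10(C14), C12 lactone C=O, C13 CH2OAc.
Retrosynthesis: cut the two ester C–O bonds (C8, C13), take C1–OH back to the ketone and the oxirane back to the E-C4=C5 alkene, then open the ten-membered ring at C3–C4 to an acyclic ynyl dienone.
Enabling feature: C3 is β to the oxygenated C1, so C1–C3 can be a vinyl ketone. The methyl-bearing oxirane C4–C5 next to ring carbon C6 of the butenolide is the retron of a propynyl group. The two fragments are joined reductively.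
Hidden pseudo-symmetry: C7 carries two propynyl carbinols (C5–C4–C15 and C9–C10–C14), so propyne is used twice. C6, C7, C8, C11, C12 and C13 come from furan-3,4-diyldimethanol, C1 from CO, and C2–C3 from a vinylstannane.
Forward order: furan, then the C8 arm, then oxidation of the furan to the butenolide ring with the C6 arm, then the dienone, then the ten-membered carbocycle, then the esters, the oxirane and the C1 carbinol.
Stereochemistry: C8 and C6 come from two ligand-controlled alkynylations with antipodal ligands. Z-C9=C10 comes from trans-hydroalumination and E-C4=C5 from syn addition in the ring closure. C4/C5 come from peripheral epoxidation steered by C6, and C1 from a CBS reduction.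

Key step: step 10

Assumption: the (S,S)-ProPhenol–zinc catalyst is taken to transfer an alkynyl group to the Si face of aryl and alkenyl aldehydes. Steps 3 and 8 need opposite faces in any case, so if the sense is the reverse the two ligand antipodes are exchanged.

Step 1
Reactants: 1 furan-3,4-diyldimethanol
Product: 2 [4-(tert-butyldimethylsilyloxymethyl)furan-3-yl]methanol
Conditions: NaH (1.0 equiv), THF, 0 °C; TBSCl (1.0 equiv), rt
Reagents that add atoms: tert-butyldimethylsilyl chloride CC(C)(C)[Si](C)(C)Cl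
Why: O-silylation of the sparingly soluble monosodium alkoxide of a symmetric diol should stop at the mono ether, which distinguishes the future C13 (silylated) from the future C8 (free).

Step 2
Reactants: 2 [4-(tert-butyldimethylsilyloxymethyl)furan-3-yl]methanol
Product: 3 4-(tert-butyldimethylsilyloxymethyl)furan-3-carbaldehyde
Conditions: activated MnO2, CH2Cl2, rt
Reagents that add atoms: none
Why: MnO2 oxidation of a heteroaryl carbinol should stop at the aldehyde and leave the furan and the silyl ether untouched.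

Step 3
Reactants: 3 4-(tert-butyldimethylsilyloxymethyl)furan-3-carbaldehyde; 4 propyne
Product: 5 (1S)-1-[4-(tert-butyldimethylsilyloxymethyl)furan-3-yl]but-2-yn-1-ol
Conditions: propyne (3 equiv), Me2Zn (3 equiv), (S,S)-ProPhenol (20 mol%), Ph3PO (40 mol%), toluene, 4 °C; aq NH4Cl
Reagents that add atoms: propyne CC#C
Why: Catalytic asymmetric alkynylation of an aromatic aldehyde by the dinuclear zinc–ProPhenol complex, in which ligand-controlled Si-face delivery of the propynyl group sets C8 as S.

Step 4
Reactants: 5 (1S)-1-[4-(tert-butyldimethylsilyloxymethyl)furan-3-yl]but-2-yn-1-ol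
Product: 7 (1S,2Z)-1-[4-(tert-butyldimethylsilyloxymethyl)furan-3-yl]-3-iodobut-2-en-1-ol, via cyclic sodium vinylalanate 6 (not isolated)
Conditions: Red-Al (NaAlH2(OCH2CH2OMe)2), THF, 0 °C to rt; then I2, THF, −78 °C
Reagents that add atoms: iodine II
Why: Hydroxyl-directed trans-hydroalumination puts aluminium on the distal alkyne carbon within a five-membered alanate, and iodinolysis with retention gives the iodide cis to C8, which fixes the Z geometry of C9=C10.

Step 5
Reactants: 7 (1S,2Z)-1-[4-(tert-butyldimethylsilyloxymethyl)furan-3-yl]-3-iodobut-2-en-1-ol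
Product: 8 3-[(1S,2Z)-1-(tert-butyldimethylsilyloxy)-3-iodobut-2-enyl]-4-(tert-butyldimethylsilyloxymethyl)furan
Conditions: TBSCl, imidazole, DMF, rt
Reagents that add atoms: tert-butyldimethylsilyl chloride CC(C)(C)[Si](C)(C)Cl
Why: Standard silylation of a secondary allylic alcohol; the bulky ether also enlarges the C8 side of the furan for the next step.

Step 6
Reactants: 8 3-[(1S,2Z)-1-(tert-butyldimethylsilyloxy)-3-iodobut-2-enyl]-4-(tert-butyldimethylsilyloxymethyl)furan
Product: 10 5-hydroxy-4-[(1S,2Z)-1-(tert-butyldimethylsilyloxy)-3-iodobut-2-enyl]-3-(tert-butyldimethylsilyloxymethyl)furan-2(5H)-one (both C6 anomers), via furan endoperoxide 9 (not isolated)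
Conditions: O2, visible light, tetraphenylporphyrin (cat.), iPr2NEt, CH2Cl2, −78 °C
Reagents that add atoms: dioxygen O=O
Why: A [4+2] addition of singlet oxygen to the furan is followed by a Kornblum–DeLaMare fragmentation in which the hindered amine should remove the less shielded bridgehead hydrogen (C12, next to CH2OTBS), so that C12 becomes the lactone carbonyl and C6 the hemiacetal, while the iodoalkene is too electron-poor for an ene reaction.

Step 7
Reactants: 10 5-hydroxy-4-[(1S,2Z)-1-(tert-butyldimethylsilyloxy)-3-iodobut-2-enyl]-3-(tert-butyldimethylsilyloxymethyl)furan-2(5H)-one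
Product: 11 methyl (2Z,4S,5Z)-4-(tert-butyldimethylsilyloxy)-2-(tert-butyldimethylsilyloxymethyl)-3-formyl-6-iodohepta-2,5-dienoate
Conditions: MeI, K2CO3, DMF, 0 °C
Reagents that add atoms: iodomethane CI
Why: O-alkylation of the ring-opened carboxylate tautomer of the pseudo-acid frees the C6 aldehyde, and the ring origin of the tetrasubstituted C7=C11 alkene keeps aldehyde and ester cis.

Step 8
Reactants: 11 methyl (2Z,4S,5Z)-4-(tert-butyldimethylsilyloxy)-2-(tert-butyldimethylsilyloxymethyl)-3-formyl-6-iodohepta-2,5-dienoate; 4 propyne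
Product: 13 (5R)-4-[(1S,2Z)-1-(tert-butyldimethylsilyloxy)-3-iodobut-2-enyl]-3-(tert-butyldimethylsilyloxymethyl)-5-(prop-1-ynyl)furan-2(5H)-one, via methylzinc alkoxide 12 (not isolated)
Conditions: propyne (3 equiv), Me2Zn (3 equiv), (R,R)-ProPhenol (20 mol%), Ph3PO (40 mol%), toluene, 4 °C to rt; aq NH4Cl
Reagents that add atoms: propyne CC#C
Why: A second zinc–ProPhenol alkynylation, now of an enal and with the antipodal ligand, delivers propynyl to the Re face and sets C6, and the zinc alkoxide lactonises onto the cis ester to close the butenolide ring.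

Step 9
Reactants: 13 (5R)-4-[(1S,2Z)-1-(tert-butyldimethylsilyloxy)-3-iodobut-2-enyl]-3-(tert-butyldimethylsilyloxymethyl)-5-(prop-1-ynyl)furan-2(5H)-one; 14 tributyl(vinyl)stannane
Product: 15 (5R)-4-[(1S,2Z)-1-(tert-butyldimethylsilyloxy)-3-methyl-4-oxohexa-2,5-dienyl]-3-(tert-butyldimethylsilyloxymethyl)-5-(prop-1-ynyl)furan-2(5H)-one
Conditions: CO (3 atm), PdCl2(MeCN)2 (5 mol%), DMF, 40 °C
Reagents that add atoms: carbon monoxide [C-]#[O+]; tributyl(vinyl)stannane C=C[Sn](CCCC)(CCCC)CCCC
Why: Carbonylative Stille coupling of an alkenyl iodide with a vinylstannane is the established route to unsymmetrical divinyl ketones and keeps the Z geometry, while CO pressure suppresses the direct coupling.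

Step 10
Reactants: 15 (5R)-4-[(1S,2Z)-1-(tert-butyldimethylsilyloxy)-3-methyl-4-oxohexa-2,5-dienyl]-3-(tert-butyldimethylsilyloxymethyl)-5-(prop-1-ynyl)furan-2(5H)-one
Product: 16 (6R,8S)-8,13-bis(tert-butyldimethylsilyloxy)-1-oxogermacra-4E,7(11),9Z-trien-12,6-olide
Conditions: Ni(cod)2 (30 mol%), PBu3 (60 mol%), Et3B (4 equiv), MeOH–THF 8:1, 50 °C, slow addition of 15 (final 2 mM)
Reagents that add atoms: none
Why: Proposed new method: zerovalent nickel binds the methyl-capped alkyne and the s-cis vinyl ketone of 15 and couples them oxidatively to a seven-membered O-bound nickel enolate metallacycle (Ni–C5=C4–C3–C2=C1–O) in which the C3–C4 bond is made; methanol then protonates the enolate at C2, Et3B hands an ethyl group to nickel, and β-hydride elimination followed by C–H reductive elimination places hydrogen on C5 syn to C3. The closest known reactions are the intermolecular nickel-catalysed reductive coupling of enones with alkynes under these Et3B/MeOH conditions, its five- and six-ring intramolecular form, and the nickel-catalysed reductive macrocyclisation of ynals, so only the medium-ring enone version is new. The ten-membered carbocycle closes in a 10-endo-dig (alkyne) and 10-endo-trig (enone) mode, and both π-bonds end up inside the ring. No stereocentre is created; the only new stereo-element, the E-C4=C5 geometry, follows from the syn addition of C3 and H across the alkyne. Three selectivities are needed: bonding at C4 rather than C5 (with a small phosphine the new bond forms at the methyl-bearing alkyne carbon, away from branched C6); reaction at the unsubstituted C2=C3 terminus rather than five-ring closure of C5 onto C9 (C9=C10 is trisubstituted, flanked by C8–OTBS, and twisted out of conjugation by its Z substituent and C14, so it should bind nickel poorly); and ring closure rather than oligomerisation (slow addition at millimolar concentration, helped by the cis relation of C6 and C8, which lets both arms leave the planar butenolide on the same face). Silyl ethers instead of esters at C8 and C13 keep allylic C–O ionisation by nickel out of play.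

Step 11
Reactants: 16 (6R,8S)-8,13-bis(tert-butyldimethylsilyloxy)-1-oxogermacra-4E,7(11),9Z-trien-12,6-olide
Product: 17 (6R,8S)-8,13-dihydroxy-1-oxogermacra-4E,7(11),9Z-trien-12,6-olide
Conditions: HF·pyridine, pyridine, THF, 0 °C to rt
Reagents that add atoms: none
Why: Buffered fluoride desilylation frees both hydroxyls without base at the acidic C6–H, and transannular hemiketal or furan formation from C8–OH and the C1 ketone should be held back by the strain of an E-alkene in the resulting smaller bridge.

Step 12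
Reactants: 17 (6R,8S)-8,13-dihydroxy-1-oxogermacra-4E,7(11),9Z-trien-12,6-olide
Product: 18 (6R,8S)-13-acetoxy-8-hydroxy-1-oxogermacra-4E,7(11),9Z-trien-12,6-olide
Conditions: AcCl (1.05 equiv), 2,4,6-collidine, CH2Cl2, −78 °C
Reagents that add atoms: acetyl chloride CC(=O)Cl
Why: Low-temperature acetylation with a hindered base is selective for the primary C13 hydroxyl over the crowded secondary C8 hydroxyl, and C1 is protected by being a ketone.

Step 13
Reactants: 18 (6R,8S)-13-acetoxy-8-hydroxy-1-oxogermacra-4E,7(11),9Z-trien-12,6-olide; 19 tigloyl chloride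
Product: 20 (6R,8S)-13-acetoxy-1-oxo-8-tigloyloxygermacra-4E,7(11),9Z-trien-12,6-olide
Conditions: 19, pyridine, DMAP (cat.), CH2Cl2, 0 °C to rt
Reagents that add atoms: tigloyl chloride C/C=C(\C)C(=O)Cl
Why: DMAP-catalysed acylation of the only free hydroxyl proceeds with retention at C8, and the E-configured tiglate is the stable isomer and should not scramble.

Step 14
Reactants: 20 (6R,8S)-13-acetoxy-1-oxo-8-tigloyloxygermacra-4E,7(11),9Z-trien-12,6-olide
Product: 21 (4R,5R,6S,8S)-13-acetoxy-4,5-epoxy-1-oxo-8-tigloyloxygermacra-7(11),9Z-dien-12,6-olide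
Conditions: mCPBA, NaHCO3, CH2Cl2, 0 °C
Reagents that add atoms: 3-chloroperbenzoic acid OOC(=O)c1cccc(Cl)c1
Why: In this Prilezhaev epoxidation C4=C5 is the only nucleophilic alkene (enone, butenolide and tiglate are electron-poor), and A1,3 strain between C15 and C6 holds H6 in the alkene plane so that the ring (C2, C7) covers one face and the peracid adds peripherally, syn to the lactone oxygen, giving 4R,5R.

Step 15
Reactants: 21 (4R,5R,6S,8S)-13-acetoxy-4,5-epoxy-1-oxo-8-tigloyloxygermacra-7(11),9Z-dien-12,6-olide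
Product: 22 (1S,4R,5R,6S,8S)-13-acetoxy-4,5-epoxy-1-hydroxy-8-tigloyloxygermacra-7(11),9Z-dien-12,6-olide (target)
Conditions: (R)-Me-CBS oxazaborolidine (0.5 equiv), catecholborane, toluene, −78 °C; aq work-up
Reagents that add atoms: none
Why: Corey–Bakshi–Shibata 1,2-reduction of the enone treats the α-methylalkenyl carbon C10 as the large group and C2H2 as the small group, so the (R)-catalyst should give 1S, and esters, lactone and oxirane are inert at this temperature.

Compound list
1 | furan-3,4-diyldimethanol | OCc1cocc1CO | starting material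
2 | [4-(tert-butyldimethylsilyloxymethyl)furan-3-yl]methanol | OCc1cocc1CO[Si](C)(C)C(C)(C)C | intermediate
3 | 4-(tert-butyldimethylsilyloxymethyl)furan-3-carbaldehyde | O=Cc1cocc1CO[Si](C)(C)C(C)(C)C | intermediate
4 | propyne | CC#C | starting material
5 | (1S)-1-[4-(tert-butyldimethylsilyloxymethyl)furan-3-yl]but-2-yn-1-ol | CC#C[C@H](O)c1cocc1CO[Si](C)(C)C(C)(C)C | intermediate
6 | cyclic sodium vinylalanate (five-membered O–Al–C10=C9–C8 ring, two 2-methoxyethoxy groups on aluminium) | CC1=C[C@@H](c2cocc2CO[Si](C)(C)C(C)(C)C)O[Al-]1(OCCOC)OCCOC.[Na+] | intermediate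
7 | (1S,2Z)-1-[4-(tert-butyldimethylsilyloxymethyl)furan-3-yl]-3-iodobut-2-en-1-ol | CC(C)(C)[Si](C)(C)OCc1cocc1[C@@H](O)/C=C(/C)I | intermediate
8 | 3-[(1S,2Z)-1-(tert-butyldimethylsilyloxy)-3-iodobut-2-enyl]-4-(tert-butyldimethylsilyloxymethyl)furan | CC(C)(C)[Si](C)(C)OCc1cocc1[C@@H](O[Si](C)(C)C(C)(C)C)/C=C(/C)I | intermediate
9 | furan endoperoxide of 8 (2,3,7-trioxabicyclo[2.2.1]hept-5-ene) | C12OOC(O1)C(CO[Si](C)(C)C(C)(C)C)=C2[C@@H](O[Si](C)(C)C(C)(C)C)/C=C(/C)I | intermediate
10 | 5-hydroxy-4-[(1S,2Z)-1-(tert-butyldimethylsilyloxy)-3-iodobut-2-enyl]-3-(tert-butyldimethylsilyloxymethyl)furan-2(5H)-one | OC1OC(=O)C(CO[Si](C)(C)C(C)(C)C)=C1[C@@H](O[Si](C)(C)C(C)(C)C)/C=C(/C)I | intermediate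
11 | methyl (2Z,4S,5Z)-4-(tert-butyldimethylsilyloxy)-2-(tert-butyldimethylsilyloxymethyl)-3-formyl-6-iodohepta-2,5-dienoate | COC(=O)/C(CO[Si](C)(C)C(C)(C)C)=C(\C=O)[C@@H](O[Si](C)(C)C(C)(C)C)/C=C(/C)I | intermediate
12 | methylzinc alkoxide from Re-face propynyl addition to the formyl group of 11 (carbinol carbon R, cis to the ester) | COC(=O)/C(CO[Si](C)(C)C(C)(C)C)=C(\[C@H](O[Zn]C)C#CC)[C@@H](O[Si](C)(C)C(C)(C)C)/C=C(/C)I | intermediate
13 | (5R)-4-[(1S,2Z)-1-(tert-butyldimethylsilyloxy)-3-iodobut-2-enyl]-3-(tert-butyldimethylsilyloxymethyl)-5-(prop-1-ynyl)furan-2(5H)-one | CC#C[C@H]1OC(=O)C(CO[Si](C)(C)C(C)(C)C)=C1[C@@H](O[Si](C)(C)C(C)(C)C)/C=C(/C)I | intermediate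
14 | tributyl(vinyl)stannane | C=C[Sn](CCCC)(CCCC)CCCC | starting material
15 | (5R)-4-[(1S,2Z)-1-(tert-butyldimethylsilyloxy)-3-methyl-4-oxohexa-2,5-dienyl]-3-(tert-butyldimethylsilyloxymethyl)-5-(prop-1-ynyl)furan-2(5H)-one | CC#C[C@H]1OC(=O)C(CO[Si](C)(C)C(C)(C)C)=C1[C@@H](O[Si](C)(C)C(C)(C)C)/C=C(/C)C(=O)C=C | intermediate
16 | (6R,8S)-8,13-bis(tert-butyldimethylsilyloxy)-1-oxogermacra-4E,7(11),9Z-trien-12,6-olide | CC(C)(C)[Si](C)(C)O[C@H]1/C=C(/C)C(=O)CC/C(C)=C/[C@H]2OC(=O)C(CO[Si](C)(C)C(C)(C)C)=C12 | intermediate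
17 | (6R,8S)-8,13-dihydroxy-1-oxogermacra-4E,7(11),9Z-trien-12,6-olide | O[C@H]1/C=C(/C)C(=O)CC/C(C)=C/[C@H]2OC(=O)C(CO)=C12 | intermediate
18 | (6R,8S)-13-acetoxy-8-hydroxy-1-oxogermacra-4E,7(11),9Z-trien-12,6-olide | O[C@H]1/C=C(/C)C(=O)CC/C(C)=C/[C@H]2OC(=O)C(COC(C)=O)=C12 | intermediate
19 | tigloyl chloride, (E)-2-methylbut-2-enoyl chloride | C/C=C(\C)C(=O)Cl | starting material
20 | (6R,8S)-13-acetoxy-1-oxo-8-tigloyloxygermacra-4E,7(11),9Z-trien-12,6-olide | C/C=C(\C)C(=O)O[C@H]1/C=C(/C)C(=O)CC/C(C)=C/[C@H]2OC(=O)C(COC(C)=O)=C12 | intermediate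
21 | (4R,5R,6S,8S)-13-acetoxy-4,5-epoxy-1-oxo-8-tigloyloxygermacra-7(11),9Z-dien-12,6-olide | C/C=C(\C)C(=O)O[C@H]1/C=C(/C)C(=O)CC[C@@]2(C)O[C@@H]2[C@H]2OC(=O)C(COC(C)=O)=C12 | intermediate
22 | (1S,4R,5R,6S,8S)-13-acetoxy-4,5-epoxy-1-hydroxy-8-tigloyloxygermacra-7(11),9Z-dien-12,6-olide | C/C=C(\C)C(=O)O[C@H]1/C=C(/C)[C@@H](O)CC[C@@]2(C)O[C@@H]2[C@H]2OC(=O)C(COC(C)=O)=C12 | target

Total step count: 15. Longest linear sequence: 15.

Steps most likely to fail

Step 10. Nickel may engage the nearby C9=C10 alkene, so that C5 and C9 close a five-membered ring. The chains may also oligomerise, or the propargylic C6–O bond may ionise. The fallback makes the same C3–C4 bond by a B-alkyl Suzuki–Miyaura macrocyclisation. An E-alkenylpalladium at C4 cannot close a small ring because its new bond is trans to C6. The fallback sets out from 13. Nozaki–Hiyama–Kishi coupling with acrolein (CrCl2, cat. NiCl2, DMF) should give the C1-epimeric dienol F1. Palladium-catalysed syn-hydrostannation of the alkyne (Bu3SnH, PdCl2(PPh3)2, THF) should place tin at the less hindered methyl-bearing carbon and give the E-alkenylstannane F2, and iodinolysis (I2, CH2Cl2, 0 °C) gives the E-alkenyl iodide F3. 9-BBN (2.5 equiv, THF) hydroborates only the terminal vinyl group and caps the hydroxyl, giving the bis-boron compound F4. Treatment in the same flask with PdCl2(dppf), AsPh3 and Cs2CO3 in DMF–THF–H2O at high dilution closes the ring to the macrocyclic allylic alcohol F5. Dess–Martin oxidation converges both C1 epimers and returns to the route at 16.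

Step 8. Addition to the fully substituted, crowded enal may be slow, and the facial selectivity may erode if the resident C8 centre opposes the ligand. The fallback gives up catalyst control in favour of separation and recycling. It sets out from 11. Propynylmagnesium bromide (THF, −78 °C) adds to the aldehyde and the alkoxide lactonises to both C6 epimers, which are separated by chromatography. The unwanted C6 epimer F6 is re-equilibrated with a catalytic amine base (DBU, CH2Cl2) through the 2-oxidofuran, in which C6 is planar, and is separated again. The route is rejoined at 13.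

Step 6. The base may remove the wrong bridgehead hydrogen of the endoperoxide, which puts the lactone carbonyl at the C6 side, or the ene reaction at C9=C10 may compete. The fallback fixes the regiochemistry by a sterically governed C–H borylation before any oxidation. It sets out from 8. Iridium-catalysed borylation ([Ir(OMe)(cod)]2, dtbpy, B2pin2, THF, 60 °C) at the less hindered α-position next to CH2OTBS should give the C12 boronate F7. Oxidation (NaBO3·4H2O, THF–H2O) and tautomerisation give the C6-unsubstituted butenolide F8. TIPSOTf/Et3N converts it into the 2-silyloxyfuran F9, and dimethyldioxirane (acetone, −78 °C) oxidises the γ-position. The route is rejoined at 10.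

Further compounds
F1 | step 10 | (5R)-4-[(1S,2Z)-1-(tert-butyldimethylsilyloxy)-4-hydroxy-3-methylhexa-2,5-dienyl]-3-(tert-butyldimethylsilyloxymethyl)-5-(prop-1-ynyl)furan-2(5H)-one (C1 epimers) | CC#C[C@H]1OC(=O)C(CO[Si](C)(C)C(C)(C)C)=C1[C@@H](O[Si](C)(C)C(C)(C)C)/C=C(/C)C(O)C=C
F2 | step 10 | E-alkenylstannane, 5-[(E)-2-(tributylstannyl)prop-1-enyl] analogue of F1 | C/C([Sn](CCCC)(CCCC)CCCC)=C\[C@H]1OC(=O)C(CO[Si](C)(C)C(C)(C)C)=C1[C@@H](O[Si](C)(C)C(C)(C)C)/C=C(/C)C(O)C=C
F3 | step 10 | E-alkenyl iodide, 5-[(E)-2-iodoprop-1-enyl] analogue of F1 | C/C(I)=C\[C@H]1OC(=O)C(CO[Si](C)(C)C(C)(C)C)=C1[C@@H](O[Si](C)(C)C(C)(C)C)/C=C(/C)C(O)C=C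
F4 | step 10 | bis-boron compound from F3 (C3–B and C1–O–B, both 9-borabicyclo[3.3.1]nonan-9-yl) | C/C(I)=C\[C@H]1OC(=O)C(CO[Si](C)(C)C(C)(C)C)=C1[C@@H](O[Si](C)(C)C(C)(C)C)/C=C(/C)C(CCB1C2CCCC1CCC2)OB1C2CCCC1CCC2
F5 | step 10 | (6R,8S)-8,13-bis(tert-butyldimethylsilyloxy)-1-hydroxygermacra-4E,7(11),9Z-trien-12,6-olide (C1 epimers) | CC(C)(C)[Si](C)(C)O[C@H]1/C=C(/C)C(O)CC/C(C)=C/[C@H]2OC(=O)C(CO[Si](C)(C)C(C)(C)C)=C12
F6 | step 8 | (5S)-epimer of 13 | CC#C[C@@H]1OC(=O)C(CO[Si](C)(C)C(C)(C)C)=C1[C@@H](O[Si](C)(C)C(C)(C)C)/C=C(/C)I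
F7 | step 6 | 2-(pinacolatoboryl) derivative of 8 (boron on the α-carbon next to CH2OTBS) | CC(C)(C)[Si](C)(C)OCc1c(B2OC(C)(C)C(C)(C)O2)occ1[C@@H](O[Si](C)(C)C(C)(C)C)/C=C(/C)I
F8 | step 6 | 4-[(1S,2Z)-1-(tert-butyldimethylsilyloxy)-3-iodobut-2-enyl]-3-(tert-butyldimethylsilyloxymethyl)furan-2(5H)-one | C1OC(=O)C(CO[Si](C)(C)C(C)(C)C)=C1[C@@H](O[Si](C)(C)C(C)(C)C)/C=C(/C)I
F9 | step 6 | 2-(triisopropylsilyloxy)furan derived from F8 | CC(C)[Si](Oc1occ([C@@H](O[Si](C)(C)C(C)(C)C)/C=C(/C)I)c1CO[Si](C)(C)C(C)(C)C)(C(C)C)C(C)C
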